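Colleague, you asked me for a quick number on the flask and sent your hunch along, so I set down what we had.

| setting | eta | beta | flask |
|---|---|---|---|
| left-handed substrate | 0.17 M | 0.38 M | 0.25 M |
| right-handed substrate | 0.17 M | 0.38 M | 0.25 M |
| partner | 2.2 equiv | 2.2 equiv | 2.20 equiv |
| free catalyst | 0.5 mol% | 0.5 mol% | 0.5 mol% |
| racemization catalyst | 3.6 mol% | 3.6 mol% | 3.6 mol% |
| added ligand | 18 mM | 18 mM | 18 mM |
| remark | run made earlier | run made earlier |  |
| time |  |  | 20 min |

| run | time / min | left-handed substrate / % | right-handed substrate / % | left-handed product / % |
|---|---|---|---|---|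
| eta | 3.00 | 46.7 | 45.7 | 5.5 |
| eta | 6.00 | 44.9 | 44.5 | 10.4 |
| eta | 8.00 | 40.3 | 41.1 | 13.8 |
| eta | 12.0 | 41.8 | 40.8 | 13.7 |
| eta | 15.0 | 40.2 | 38.0 | 16.7 |
| eta | 20.0 | 39.4 | 38.7 | 19.4 |
| beta | 3.00 | 34.8 | 38.7 | 22.7 |
| beta | 6.00 | 33.7 | 33.6 | 29.5 |
| beta | 8.00 | 31.9 | 31.1 | 36.5 |
| beta | 12.0 | 28.4 | 28.0 | 38.9 |
| beta | 15.0 | 26.4 | 27.4 | 39.8 |
| beta | 20.0 | 25.0 | 27.8 | 43.7 |

(standard deviation of a reading: 1 percentage point)

- free catalyst is single-handed; left-handed substrate and right-handed substrate are mirror images of each other, charged as a racemate, each of them at the stated concentration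
- the numbers in the tables scatter by 1 percentage point (one standard deviation)
- an excess is below zero if the other one leads

- part of the left-handed substrate and right-handed substrate charged together that has reacted at 20 min
- excess of left-handed product over right-handed product in the product at 20 min
- excess of right-handed substrate over left-handed substrate among what is left of the two at 20 min

I started from the symmetric case as the zero of the scale: a catalyst blind to handedness makes the two products equally, so eP is zero. The tables list no right-handed product, so I read it as the gap, the part of the charge missing once both substrates and the left-handed product were counted. The eta run kept its substrates nearly level, 39.4 % against 38.7 % at 20.0 min. With level substrates, and both hands assumed to use the same catalyst, the two products should form in a steady ratio however fast the reaction runs.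

Each gap was a difference of three readings, each scattering by 1 percentage point, so I pooled both runs. Counted as fractions of the charge, they summed to 291 of left-handed product against 40.5 of gap. I kept 7.18 as the split, left-handed product formed per right-handed product formed, which is a reading of the selectivity factor. A blind catalyst would give a split of 1. Mine gave eP = 75.5 %.

For c I interpolated in charge between the reacted parts at 20.0 min, 21.9 % in the eta run and 47.2 % in the beta run, and got 31.5 %. For eS I said close to zero.

Your forecast, “These runs read as a dynamic kinetic resolution”, gave c = 32 %, eP = 75 % and eS = 2 %.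

The flask gave c = 33.7 %, eP = 76.9 % and eS = 0.351 %.

    partner → decomposition product (k = 4.30 × 10⁻⁴ min⁻¹)
    partner + free catalyst + right-handed substrate → free catalyst + right-handed product (k = 27.0 L² mol⁻² min⁻¹)
    racemization catalyst + added ligand ⇌ idle complex (K = 120 L mol⁻¹, k = 19.0 L mol⁻¹ min⁻¹)
    left-handed substrate + racemization catalyst ⇌ right-handed substrate + racemization catalyst, rate k4*[racemization catalyst]*[left-handed substrate] forward; the back reaction follows from the equilibrium constant (k = 260 L mol⁻¹ min⁻¹)
    partner + free catalyst + left-handed substrate → free catalyst + left-handed product (k = 210 L² mol⁻² min⁻¹)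
    2 free catalyst ⇌ resting dimer (K = 35000 L mol⁻¹, k = 140 L mol⁻¹ min⁻¹)

In this flask the resting dimer, the catalyst's resting state, held 41.0 % of the catalyst charged at 2.00 min and 85.2 % at 20.0 min, while eP read 76.8 % at 5.00 min. The split applied to the 33.7 % reacted gives 29.6 % of left-handed product, and the flask held 29.8 %. A second flask, charged with 5.50 equiv of partner, reached c = 65.1 %. The split gives 57.2 % of left-handed product there, and that flask held 57.4 % at 20.0 min.

The readings were computed with constants of no real substance; scatter was added.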